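**Assumption:** the target (5,6,3',4'-tetrahydroxyflavone 7-O-sulfate) has no stereocentres, so there is no enantiomer to control. It is delivered as the free hydrogen sulfate shown in the SMILES. Only substrates and intermediates are numbered; atom-donating reagents are given by name and SMILES in each step.

## Retrosynthetic overview

1. Target ⇐ 7-O-(trichloroethyl sulfate) tri-O-benzyl flavone 10 (one reductive unmasking) ⇐ 5,7-dihydroxy flavone 9, where the chelated 5-OH is inert so sulfation can only occur at 7-OH.
2. Key step: the pyranone (C ring) is made last, in one Pd-catalysed three-component carbonylative Sonogashira annulation of an o-iodophenol, CO and an aryl acetylene (forms C4a–C4, C4–C3 and O1–C2). This replaces the usual acetophenone/Baker–Venkataraman or chalcone route.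
3. A ring: a symmetric 4-benzyloxy-3,5-bis(MOM-oxy)phenol from 3,4,5-trihydroxybenzaldehyde (4-O-benzylation, MOM protection, Dakin oxidation). Symmetry removes any regiochemical question in the iodination and annulation; the 5-O and 7-O are told apart later by chelation alone.
4. B ring: 3,4-bis(benzyloxy)phenylacetylene from the aldehyde by Ohira–Bestmann homologation.
5. Ring order: A and B are pre-formed arenes; C is closed by the annulation.

## Route

**Step 1**
Reactants: 1, 3,4,5-trihydroxybenzaldehyde
Product: 2, 4-(benzyloxy)-3,5-dihydroxybenzaldehyde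
Conditions: BnBr (1.0 equiv), NaHCO3, NaI (cat.), DMF, 40 °C
Reagents that add atoms: benzyl bromide, BrCc1ccccc1
Why: Williamson etherification; the 4-OH para to the aldehyde is by far the most acidic, so bicarbonate ionises and alkylates only that position.

**Step 2**
Reactants: 2, 4-(benzyloxy)-3,5-dihydroxybenzaldehyde
Product: 3, 4-(benzyloxy)-3,5-bis(methoxymethoxy)benzaldehyde
Conditions: MOMCl (2.5 equiv), iPr2NEt, CH2Cl2, 0 °C → rt
Reagents that add atoms: chloromethyl methyl ether, COCCl (two equivalents incorporated)
Why: Standard MOM acetal protection of the two equivalent phenols; MOM is stable to the peracid, base and Pd/amine steps that follow and is removable without touching benzyl ethers.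

**Step 3**
Reactants: 3, 4-(benzyloxy)-3,5-bis(methoxymethoxy)benzaldehyde
Product: 4, 4-(benzyloxy)-3,5-bis(methoxymethoxy)phenol
Conditions: mCPBA, NaHCO3, CH2Cl2, 0 °C → rt; Na2S2O3 quench; then K2CO3, MeOH, rt
Reagents that add atoms: mCPBA, O=C(OO)c1cccc(Cl)c1 (one O)
Why: Dakin-type Baeyer–Villiger oxidation; the electron-rich trialkoxyaryl group migrates to give the aryl formate, which is methanolysed to the single free phenol that will become O1. The bicarbonate buffer protects the MOM groups.

**Step 4**
Reactants: 4, 4-(benzyloxy)-3,5-bis(methoxymethoxy)phenol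
Product: 5, 4-(benzyloxy)-2-iodo-3,5-bis(methoxymethoxy)phenol
Conditions: NIS (1.0 equiv), MeCN, −20 → 0 °C, dark
Reagents that add atoms: N-iodosuccinimide, O=C1CCC(=O)N1I
Why: Electrophilic aromatic iodination; the para position is blocked and the two ortho positions are equivalent, so only one mono-iodide can form.

**Step 5**
Reactants: 6, 3,4-bis(benzyloxy)benzaldehyde
Product: 7, 1,2-bis(benzyloxy)-4-ethynylbenzene
Conditions: Ohira–Bestmann reagent, K2CO3, MeOH/THF, rt
Reagents that add atoms: dimethyl (1-diazo-2-oxopropyl)phosphonate, COP(=O)(OC)C(=[N+]=[N-])C(C)=O (one C)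
Why: Seyferth–Gilbert/Ohira–Bestmann homologation converts a non-enolisable aryl aldehyde directly into the terminal alkyne under mild base.

**Step 6 (key step)**
Reactants: 5, 4-(benzyloxy)-2-iodo-3,5-bis(methoxymethoxy)phenol; 7, 1,2-bis(benzyloxy)-4-ethynylbenzene
Product: 8, 6-(benzyloxy)-2-[3,4-bis(benzyloxy)phenyl]-5,7-bis(methoxymethoxy)-4H-chromen-4-one
Conditions: PdCl2(dppf) (5 mol %), CO (10 bar), Et2NH/DMF, 100 °C, Cu-free
Reagents that add atoms: carbon monoxide, [C-]#[O+]
Why: Pd-catalysed carbonylative Sonogashira coupling gives the o-hydroxyaryl ynone, and Et2NH adds to it to form a β-aminoenone that the only free phenol displaces in 6-endo fashion, giving the flavone and not the aurone. Running Cu-free under CO pressure suppresses direct Sonogashira coupling and benzofuran formation.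

**Step 7**
Reactants: 8, the bis-MOM flavone
Product: 9, 6-(benzyloxy)-2-[3,4-bis(benzyloxy)phenyl]-5,7-dihydroxy-4H-chromen-4-one
Conditions: 3 M HCl, MeOH/THF, 50 °C
Reagents that add atoms: none
Why: Acid-catalysed acetal cleavage removes both MOM groups, while the benzyl ethers and the flavone are stable to dilute HCl.

**Step 8**
Reactants: 9, the 5,7-dihydroxy tri-O-benzyl flavone
Product: 10, 6-(benzyloxy)-2-[3,4-bis(benzyloxy)phenyl]-5-hydroxy-4-oxo-4H-chromen-7-yl 2,2,2-trichloroethyl sulfate
Conditions: Cl3CCH2OSO2Cl (1.2 equiv), Et3N, DMAP, THF, 0 °C → rt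
Reagents that add atoms: 2,2,2-trichloroethyl chlorosulfate, ClS(=O)(=O)OCC(Cl)(Cl)Cl
Why: Sulfurylation with a protected sulfating agent; the acidic 7-OH reacts, while the 5-OH is hydrogen-bonded to C4=O and peri-hindered and stays free. The product is a neutral sulfate diester that can be purified on silica.

**Step 9**
Reactants: 10, the trichloroethyl sulfate diester
Product: 11, 6-hydroxyluteolin 7-sulfate, 2-(3,4-dihydroxyphenyl)-5,6-dihydroxy-4-oxo-4H-chromen-7-yl hydrogen sulfate
Conditions: 10% Pd/C, HCO2NH4, MeOH/THF, rt (H2 balloon to complete), under Ar work-up; Dowex 50W (H+), 0 °C; lyophilise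
Reagents that add atoms: none
Why: Catalytic transfer hydrogenolysis cleaves the trichloroethyl group by reductive fragmentation and the three O-benzyl ethers in one operation. The aryl sulfate monoester anion is inert to Pd/H, and cold H+ exchange converts the ammonium salt to the acid form.

## Compound list

1 | 3,4,5-trihydroxybenzaldehyde | O=Cc1cc(O)c(O)c(O)c1 | starting material
2 | 4-(benzyloxy)-3,5-dihydroxybenzaldehyde | O=Cc1cc(O)c(OCc2ccccc2)c(O)c1 | intermediate
3 | 4-(benzyloxy)-3,5-bis(methoxymethoxy)benzaldehyde | O=Cc1cc(OCOC)c(OCc2ccccc2)c(OCOC)c1 | intermediate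
4 | 4-(benzyloxy)-3,5-bis(methoxymethoxy)phenol | Oc1cc(OCOC)c(OCc2ccccc2)c(OCOC)c1 | intermediate
5 | 4-(benzyloxy)-2-iodo-3,5-bis(methoxymethoxy)phenol | Oc1cc(OCOC)c(OCc2ccccc2)c(OCOC)c1I | intermediate
6 | 3,4-bis(benzyloxy)benzaldehyde | O=Cc1ccc(OCc2ccccc2)c(OCc2ccccc2)c1 | starting material
7 | 1,2-bis(benzyloxy)-4-ethynylbenzene | C#Cc1ccc(OCc2ccccc2)c(OCc2ccccc2)c1 | intermediate
8 | 6-(benzyloxy)-2-[3,4-bis(benzyloxy)phenyl]-5,7-bis(methoxymethoxy)-4H-chromen-4-one | O=c1cc(-c2ccc(OCc3ccccc3)c(OCc3ccccc3)c2)oc2cc(OCOC)c(OCc3ccccc3)c(OCOC)c12 | intermediate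
9 | 6-(benzyloxy)-2-[3,4-bis(benzyloxy)phenyl]-5,7-dihydroxy-4H-chromen-4-one | O=c1cc(-c2ccc(OCc3ccccc3)c(OCc3ccccc3)c2)oc2cc(O)c(OCc3ccccc3)c(O)c12 | intermediate
10 | 6-(benzyloxy)-2-[3,4-bis(benzyloxy)phenyl]-5-hydroxy-4-oxo-4H-chromen-7-yl 2,2,2-trichloroethyl sulfate | O=c1cc(-c2ccc(OCc3ccccc3)c(OCc3ccccc3)c2)oc2cc(OS(=O)(=O)OCC(Cl)(Cl)Cl)c(OCc3ccccc3)c(O)c12 | intermediate
11 | 6-hydroxyluteolin 7-sulfate | O=c1cc(-c2ccc(O)c(O)c2)oc2cc(OS(=O)(=O)O)c(O)c(O)c12 | target

## Summary

Total steps: 9. Longest linear sequence: 8 (Steps 1–4, 6–9, from compound 1); Step 5 is the one-step side branch.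

Three steps most likely to fail, with fallbacks:

- **Step 6 (carbonylative annulation on a di-ortho-substituted, electron-rich iodophenol).** Risks are direct Sonogashira coupling to a benzofuran, or aurone formation. Fallback: drop Pd/CO. Silylate the phenol of 5, do I/Mg exchange (iPrMgCl·LiCl), and add the aryl Grignard to the Weinreb amide of 3-[3,4-bis(benzyloxy)phenyl]propiolic acid (from 7) to make the ynone; then desilylate and close with Et2NH to give 8.
- **Step 9 (simultaneous trichloroethyl and tri-benzyl removal).** Risks are over-reduction of C2=C3, incomplete debenzylation, and air oxidation of the product. Fallback: separate the two events without hydrogenation. Debenzylate at the acid-stable diester stage with BCl3/pentamethylbenzene at −78 °C, then release the sulfate with Zn/HCO2NH4.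
- **Step 1 (mono-benzylation of a triol).** Risk is over- or mis-alkylation. Fallback: use the ester series. Methyl 4-(benzyloxy)-3,5-dihydroxybenzoate (from methyl gallate) is MOM-protected, reduced to the benzylic alcohol (LiAlH4) and oxidised (MnO2) to rejoin the route at aldehyde 3.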